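**Plan** (labdane numbering: C1–C10 decalin, C17 on C8, C18 = 4α‑CH3, C19 = 4β‑CH2O, C20 on C10, chain C11–C16; β = face of C20)
- Retrosynthesis: cut C13=C14 (Horner–Wadsworth–Emmons), then C9–C11 (alkyl–alkenyl Suzuki coupling of a Δ8 enol triflate), then C3–O (2α,3α‑epoxide of a Δ2 alkene), and last C1–C10 and C4–C5 together.
- Enabling feature: ring B (O on C6, C8=C9, CH3 on C8 and C10, H on C5 and C7) is 2,6‑dimethyl‑1,4‑benzoquinone at a lower oxidation level. Once C3–OH is traced back to a C2=C3 alkene, ring A is a cyclohexene whose C1–C4 unit is a diene across the quinone C5=C10 bond.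
- Forward: ring B is bought as the quinone and ring A is closed onto it in one Diels–Alder step with a Z‑2‑methylpenta‑2,4‑dienyl silyl ether. C5 is then inverted, ring B is reduced and made into the C9 triflate, ring A is epoxidised, and the C11–C16 chain is joined in two pieces.
- Stereochemistry: C10 (absolute) from a chiral oxazaborolidinium catalyst; C4 from the endo rule plus the Z diene; C5 by kinetic protonation; C6 and C3 by substrate control (α‑face hydride, α‑face epoxidation, diaxial opening); 13E from the olefination.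

Key step: step 4

Assumption: the (R)‑oxazaborolidinium catalyst is taken to leave open the quinone face that leads to the 10β‑methyl adduct drawn; if the sense is the opposite, the (S)‑catalyst is used and nothing else changes.

**Step 1**
Reactants: 1 prop‑2‑yn‑1‑ol
Product: 3 (Z)‑3‑iodo‑2‑methylprop‑2‑en‑1‑ol, via chelated alkenylmagnesium alkoxide 2 (not isolated)
Conditions: MeMgBr (3 equiv), CuI (10 mol %), Et2O/THF, −10 °C to rt; then I2, −78 to 0 °C
Reagents that add atoms: methylmagnesium bromide, C[Mg]Br; iodine, [I][I]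
Why: Copper‑catalysed anti‑carbomagnesiation of the propargylic magnesium alkoxide puts methyl on the internal carbon and magnesium on the terminal carbon cis to CH2O through a five‑membered chelate, and iodinolysis with retention fixes the Z geometry that later becomes the 4β‑CH2O group.

**Step 2**
Reactants: 3 (Z)‑3‑iodo‑2‑methylprop‑2‑en‑1‑ol
Product: 4 (Z)‑tert‑butyl[(3‑iodo‑2‑methylprop‑2‑en‑1‑yl)oxy]diphenylsilane
Conditions: TBDPSCl, imidazole, CH2Cl2, 0 °C to rt
Reagents that add atoms: tert‑butyl(chloro)diphenylsilane, CC(C)(C)[Si](Cl)(c1ccccc1)c1ccccc1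
Why: Standard silylation of a primary allylic alcohol; the bulky, weakly basic silyl ether should survive the Lewis acid of step 4 and every later step up to step 15.

**Step 3**
Reactants: 4 (Z)‑tert‑butyl[(3‑iodo‑2‑methylprop‑2‑en‑1‑yl)oxy]diphenylsilane
Product: 5 (Z)‑tert‑butyl[(2‑methylpenta‑2,4‑dien‑1‑yl)oxy]diphenylsilane
Conditions: Bu3SnCH=CH2, Pd(PPh3)4 (5 mol %), CuI (10 mol %), DMF, rt to 45 °C
Reagents that add atoms: tributyl(vinyl)stannane, C=C[Sn](CCCC)(CCCC)CCCC
Why: Stille coupling of an alkenyl iodide proceeds with retention of double‑bond geometry and gives the diene with CH2OSi cis to the vinyl group.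

**Step 4**
Reactants: 5 (Z)‑tert‑butyl[(2‑methylpenta‑2,4‑dien‑1‑yl)oxy]diphenylsilane; 6 2,6‑dimethyl‑1,4‑benzoquinone
Product: 7 cis‑fused Diels–Alder adduct (5β‑H, 10β‑CH3, 4β‑CH2OSi)
Conditions: (R)‑1‑(2‑methylphenyl)‑3,3‑diphenyltetrahydro‑1H,3H‑pyrrolo[1,2‑c][1,3,2]oxazaborole (20 mol %), Tf2NH (18 mol %), CH2Cl2, −78 to −40 °C
Reagents that add atoms: none
Why: Catalytic enantioselective Diels–Alder reaction, the closest known type being oxazaborolidinium‑catalysed cycloadditions of methyl‑substituted 1,4‑benzoquinones that create an angular methyl centre: the boron cation binds the C6 carbonyl, the only one flanked by C–H on both sides, so that the methyl‑bearing C10 becomes the β‑carbon of the activated enone. The diene is 1,1‑disubstituted at C4, which makes the free terminus C1 its nucleophilic end; C1–C10 therefore runs ahead of C4–C5 in a concerted but asynchronous [4+2] addition, and sterics agree because the fully substituted C4 meets the C–H carbon C5. Ring A closes as a cyclohexene, suprafacially on both partners, through the endo transition state with ring B under the diene. C10 and C5 are set together (cis) by the quinone face that the catalyst leaves open, which fixes the absolute configuration, and C4 follows from the endo rule combined with the Z geometry: the inside CH2OSi group ends cis to the exo groups H‑5 and CH3‑20, the outside methyl trans to them. The step needs regio‑, endo‑ and enantiofacial selectivity and mono‑addition; the two C=C bonds of the quinone are equivalent, the remaining ene‑dione double bond is trisubstituted and deactivated towards a second addition, and the diene geometry made in steps 1 to 3 is what turns endo selectivity into the 4β‑CH2O configuration. The cis ring fusion that any such cycloaddition must give is corrected in step 5.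

**Step 5**
Reactants: 7 cis‑fused Diels–Alder adduct
Product: 9 trans‑fused enedione (5α‑H), via trimethylsilyl dienol ether 8 (not isolated)
Conditions: TMSOTf, Et3N, CH2Cl2, 0 °C to rt; then 0.5 M HCl, THF, −20 °C; used at once
Reagents that add atoms: none
Why: Soft enolisation of the C6 ketone has only C5–H available in the α‑position (C10 is quaternary, C7 is sp2) and under equilibrating conditions should favour the linearly conjugated C5=C6–C7=C8–C9=O dienol ether over the cross‑conjugated C17 isomer; kinetic C‑protonation of this silyl enol ether should then occur on the α face, anti to the β‑axial C20 methyl and C19 CH2OSi groups on the two flanking quaternary carbons, which gives the trans ring fusion whatever the cis/trans equilibrium may be (ketonisation under kinetic control).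

**Step 6**
Reactants: 9 trans‑fused enedione
Product: 10 6β‑hydroxy enone
Conditions: NaBH4, CeCl3·7H2O, MeOH/CH2Cl2, −78 °C
Reagents that add atoms: none
Why: Luche 1,2‑reduction should take the less hindered C6 carbonyl (C9 lies between the quaternary C10 and the C8 methyl), with hydride entering from the α face opposite the axial C19 and C20 groups to give the 6β alcohol; the reduction also removes the epimerisable α‑carbonyl position at C5.

**Step 7**
Reactants: 10 6β‑hydroxy enone
Product: 11 6β‑silyloxy enone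
Conditions: TBSOTf, 2,6‑lutidine, CH2Cl2, 0 °C to rt
Reagents that add atoms: tert‑butyldimethylsilyl trifluoromethanesulfonate, CC(C)(C)[Si](C)(C)OS(=O)(=O)C(F)(F)F
Why: Silyl triflate silylation of a hindered axial secondary alcohol; the ether prevents alkoxide side reactions in step 8.

**Step 8**
Reactants: 11 6β‑silyloxy enone
Product: 13 Δ8 enol triflate, via lithium enolate 12 (not isolated)
Conditions: LiBH(s‑Bu)3 (1.1 equiv), THF, −78 °C; then PhNTf2, −78 to 0 °C
Reagents that add atoms: N‑phenylbis(trifluoromethanesulfonimide), O=S(=O)(N(c1ccccc1)S(=O)(=O)C(F)(F)F)C(F)(F)F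
Why: Conjugate hydride reduction of a β‑unsubstituted cyclohexenone by a trialkylborohydride gives the C8=C9 enolate regiospecifically (C10 is quaternary), and O‑triflation traps it as the tetrasubstituted enol triflate, creating C7H2 and the future C8=C9 bond.

**Step 9**
Reactants: 13 Δ8 enol triflate
Product: 14 2α,3α‑epoxy enol triflate
Conditions: mCPBA, NaHCO3, CH2Cl2, 0 °C
Reagents that add atoms: 3‑chloroperoxybenzoic acid, O=C(OO)c1cccc(Cl)c1
Why: Prilezhaev epoxidation should pick the only electron‑rich alkene (the enol triflate is deactivated) and take place on the α face, because the β face of ring A is covered by the axial C20 methyl and C19 CH2OSi groups.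

**Step 10**
Reactants: 14 2α,3α‑epoxy enol triflate; 15 2‑methyl‑2‑vinyl‑1,3‑dioxolane
Product: 17 coupled epoxy ketal, via B‑alkyl‑9‑BBN 16 (not isolated)
Conditions: 15, 9‑BBN dimer, THF, 0 °C to rt; then 14, PdCl2(dppf) (10 mol %), AsPh3 (10 mol %), K3PO4 (3 M aq.), DMF, 50 °C
Reagents that add atoms: none
Why: Anti‑Markovnikov hydroboration of the terminal alkene and B‑alkyl Suzuki–Miyaura coupling with the alkenyl triflate form C9–C11; 2,6,6‑trisubstituted cyclohexenyl triflates are established partners in this coupling, and the epoxide, ketal and silyl ethers should be inert to it.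

**Step 11**
Reactants: 17 coupled epoxy ketal
Product: 18 3α‑hydroxy ketal
Conditions: LiAlH4, THF, 0 °C to reflux
Reagents that add atoms: none
Why: Hydride should open the 2α,3α‑epoxide in the trans‑diaxial sense (Fürst–Plattner rule) by attack at C2, the carbon remote from the quaternary C4, which leaves the axial 3α alcohol; ketal, silyl ethers and the tetrasubstituted alkene are not touched.

**Step 12**
Reactants: 18 3α‑hydroxy ketal
Product: 19 C13 methyl ketone
Conditions: PPTS (cat.), acetone/H2O, 55 °C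
Reagents that add atoms: water, O
Why: Mild acid‑catalysed ketal hydrolysis frees the methyl ketone without cleaving the hindered TBS ether or the TBDPS ether.

**Step 13**
Reactants: 19 C13 methyl ketone
Product: 20 ethyl (13E)‑enoate
Conditions: (EtO)2P(O)CH2CO2Et, NaH, THF, 0 to 50 °C
Reagents that add atoms: triethyl phosphonoacetate, CCOC(=O)CP(=O)(OCC)OCC
Why: Horner–Wadsworth–Emmons olefination of the methyl ketone should give the trisubstituted enoate with the ester trans to the larger C12 chain (13E) as the major isomer, separable from the Z isomer; an extra equivalent of base covers the free 3‑OH.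

**Step 14**
Reactants: 20 ethyl (13E)‑enoate
Product: 21 bis‑silylated dienoic acid
Conditions: LiOH·H2O, THF/MeOH/H2O, 40 °C; then 1 M HCl to pH 3
Reagents that add atoms: lithium hydroxide, [Li+].[OH-]
Why: Saponification of the ethyl ester; the hindered silyl ethers are stable to aqueous LiOH.

**Step 15**
Reactants: 21 bis‑silylated dienoic acid
Product: 22 (13E)‑3α,6β,19‑trihydroxylabda‑8,13‑dien‑15‑oic acid
Conditions: Bu4NF, THF, 50 °C; acidic work‑up
Reagents that add atoms: none
Why: Fluoride‑mediated desilylation (Si–F bond formation) releases the 6β‑ and 19‑hydroxy groups without touching a stereocentre and gives the target.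

**Compound list**
1 | prop‑2‑yn‑1‑ol | C#CCO | starting material
2 | bromomagnesium (Z)‑3‑(bromomagnesio)‑2‑methylprop‑2‑en‑1‑olate | Br[Mg]/C=C(/C)CO[Mg]Br | intermediate
3 | (Z)‑3‑iodo‑2‑methylprop‑2‑en‑1‑ol | I/C=C(/C)CO | intermediate
4 | (Z)‑tert‑butyl[(3‑iodo‑2‑methylprop‑2‑en‑1‑yl)oxy]diphenylsilane | I/C=C(/C)CO[Si](c1ccccc1)(c1ccccc1)C(C)(C)C | intermediate
5 | (Z)‑tert‑butyl[(2‑methylpenta‑2,4‑dien‑1‑yl)oxy]diphenylsilane | C=C/C=C(/C)CO[Si](c1ccccc1)(c1ccccc1)C(C)(C)C | intermediate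
6 | 2,6‑dimethyl‑1,4‑benzoquinone | CC1=CC(=O)C=C(C)C1=O | starting material
7 | (5β)‑19‑(tert‑butyldiphenylsilyloxy)‑11,12,13,14,15,16‑hexanorlabda‑2,7‑diene‑6,9‑dione; cis‑fused, with H‑5, CH3‑20 and CH2OSi‑19 on the β face | CC1=CC(=O)[C@@H]2[C@@](C)(CO[Si](c3ccccc3)(c3ccccc3)C(C)(C)C)C=CC[C@]2(C)C1=O | intermediate
8 | 19‑(tert‑butyldiphenylsilyloxy)‑6‑(trimethylsilyloxy)‑11,12,13,14,15,16‑hexanorlabda‑2,5,7‑trien‑9‑one | CC1=CC(O[Si](C)(C)C)=C2[C@@](C)(CO[Si](c3ccccc3)(c3ccccc3)C(C)(C)C)C=CC[C@]2(C)C1=O | intermediate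
9 | (5α)‑19‑(tert‑butyldiphenylsilyloxy)‑11,12,13,14,15,16‑hexanorlabda‑2,7‑diene‑6,9‑dione; trans‑fused | CC1=CC(=O)[C@H]2[C@@](C)(CO[Si](c3ccccc3)(c3ccccc3)C(C)(C)C)C=CC[C@]2(C)C1=O | intermediate
10 | (5α)‑19‑(tert‑butyldiphenylsilyloxy)‑6β‑hydroxy‑11,12,13,14,15,16‑hexanorlabda‑2,7‑dien‑9‑one | CC1=C[C@@H](O)[C@H]2[C@@](C)(CO[Si](c3ccccc3)(c3ccccc3)C(C)(C)C)C=CC[C@]2(C)C1=O | intermediate
11 | (5α)‑6β‑(tert‑butyldimethylsilyloxy)‑19‑(tert‑butyldiphenylsilyloxy)‑11,12,13,14,15,16‑hexanorlabda‑2,7‑dien‑9‑one | CC1=C[C@@H](O[Si](C)(C)C(C)(C)C)[C@H]2[C@@](C)(CO[Si](c3ccccc3)(c3ccccc3)C(C)(C)C)C=CC[C@]2(C)C1=O | intermediate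
12 | lithium (5α)‑6β‑(tert‑butyldimethylsilyloxy)‑19‑(tert‑butyldiphenylsilyloxy)‑11,12,13,14,15,16‑hexanorlabda‑2,8‑dien‑9‑olate | [Li+].CC1=C([O-])[C@@]2(C)CC=C[C@](C)(CO[Si](c3ccccc3)(c3ccccc3)C(C)(C)C)[C@@H]2[C@H](O[Si](C)(C)C(C)(C)C)C1 | intermediate
13 | (5α)‑6β‑(tert‑butyldimethylsilyloxy)‑19‑(tert‑butyldiphenylsilyloxy)‑11,12,13,14,15,16‑hexanorlabda‑2,8‑dien‑9‑yl trifluoromethanesulfonate | CC1=C(OS(=O)(=O)C(F)(F)F)[C@@]2(C)CC=C[C@](C)(CO[Si](c3ccccc3)(c3ccccc3)C(C)(C)C)[C@@H]2[C@H](O[Si](C)(C)C(C)(C)C)C1 | intermediate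
14 | (5α)‑2α,3α‑epoxy‑6β‑(tert‑butyldimethylsilyloxy)‑19‑(tert‑butyldiphenylsilyloxy)‑11,12,13,14,15,16‑hexanorlabd‑8‑en‑9‑yl trifluoromethanesulfonate | CC1=C(OS(=O)(=O)C(F)(F)F)[C@@]2(C)C[C@H]3O[C@H]3[C@](C)(CO[Si](c4ccccc4)(c4ccccc4)C(C)(C)C)[C@@H]2[C@H](O[Si](C)(C)C(C)(C)C)C1 | intermediate
15 | 2‑methyl‑2‑vinyl‑1,3‑dioxolane | C=CC1(C)OCCO1 | starting material
16 | 9‑[2‑(2‑methyl‑1,3‑dioxolan‑2‑yl)ethyl]‑9‑borabicyclo[3.3.1]nonane | CC1(CCB2C3CCCC2CCC3)OCCO1 | intermediate
17 | 13,13‑(ethylenedioxy)‑2α,3α‑epoxy‑6β‑(tert‑butyldimethylsilyloxy)‑19‑(tert‑butyldiphenylsilyloxy)‑14,15‑dinorlabd‑8‑ene | CC1=C(CCC2(C)OCCO2)[C@@]3(C)C[C@H]4O[C@H]4[C@](C)(CO[Si](c5ccccc5)(c5ccccc5)C(C)(C)C)[C@@H]3[C@H](O[Si](C)(C)C(C)(C)C)C1 | intermediate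
18 | 13,13‑(ethylenedioxy)‑6β‑(tert‑butyldimethylsilyloxy)‑19‑(tert‑butyldiphenylsilyloxy)‑14,15‑dinorlabd‑8‑en‑3α‑ol | CC1=C(CCC2(C)OCCO2)[C@@]3(C)CC[C@@H](O)[C@](C)(CO[Si](c4ccccc4)(c4ccccc4)C(C)(C)C)[C@@H]3[C@H](O[Si](C)(C)C(C)(C)C)C1 | intermediate
19 | 3α‑hydroxy‑6β‑(tert‑butyldimethylsilyloxy)‑19‑(tert‑butyldiphenylsilyloxy)‑14,15‑dinorlabd‑8‑en‑13‑one | CC1=C(CCC(C)=O)[C@@]2(C)CC[C@@H](O)[C@](C)(CO[Si](c3ccccc3)(c3ccccc3)C(C)(C)C)[C@@H]2[C@H](O[Si](C)(C)C(C)(C)C)C1 | intermediate
20 | ethyl (13E)‑3α‑hydroxy‑6β‑(tert‑butyldimethylsilyloxy)‑19‑(tert‑butyldiphenylsilyloxy)labda‑8,13‑dien‑15‑oate | CC1=C(CC/C(C)=C/C(=O)OCC)[C@@]2(C)CC[C@@H](O)[C@](C)(CO[Si](c3ccccc3)(c3ccccc3)C(C)(C)C)[C@@H]2[C@H](O[Si](C)(C)C(C)(C)C)C1 | intermediate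
21 | (13E)‑3α‑hydroxy‑6β‑(tert‑butyldimethylsilyloxy)‑19‑(tert‑butyldiphenylsilyloxy)labda‑8,13‑dien‑15‑oic acid | CC1=C(CC/C(C)=C/C(=O)O)[C@@]2(C)CC[C@@H](O)[C@](C)(CO[Si](c3ccccc3)(c3ccccc3)C(C)(C)C)[C@@H]2[C@H](O[Si](C)(C)C(C)(C)C)C1 | intermediate
22 | (13E)‑3α,6β,19‑trihydroxylabda‑8,13‑dien‑15‑oic acid, (3R,4S,5R,6R,10S) | CC1=C(CC/C(C)=C/C(=O)O)[C@@]2(C)CC[C@@H](O)[C@](C)(CO)[C@@H]2[C@H](O)C1 | target

**Count and risks**
Total steps: 15. Longest linear sequence: 15 (1 to 22); 6 and 15 are bought.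

Step 4. The Z diene must reach a cisoid conformation with the CH2OSi group inside, so the cycloaddition may be slow; ionisation or oligomerisation of the allylic silyl ether may then compete, and catalyst control of the quinone face may be incomplete. Fallback: setting out from 5 and 6, the addition is driven with a stoichiometric achiral Lewis acid (BF3·OEt2, CH2Cl2, −78 °C), which keeps the same regio‑ and endo‑preference and should give 7 as the racemate, that is together with the mirror‑image adduct F1. Compound 7 is separated from the mirror‑image adduct F1 by preparative chromatography on a chiral stationary phase, and the route is rejoined at 7.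

Step 5. Protonation of the dienol ether may show poor facial selectivity and return the cis isomer, which is likely to be the more stable one. Fallback: setting out from 8, N‑bromosuccinimide (THF, −78 °C) gives the 5‑bromo enedione F2 (configuration at C5 of no consequence). Reduction with (Me3Si)3SiH and Et3B/air in toluene at −78 °C generates the planar C5 radical, and hydrogen‑atom transfer from the bulky silane should occur on the open α face, so that steric rather than stereoelectronic control sets the 5α‑H; the route is rejoined at 9.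

Step 13. The olefination of the methyl ketone may give insufficient E/Z selectivity. Fallback: setting out from 19, the 3‑OH is silylated (TESOTf, 2,6‑lutidine) to the triethylsilyl ether F3. LDA and ClP(O)(OEt)2 (THF, −78 °C) give the enol phosphate F4, which eliminates with more LDA to the terminal alkyne F5. Zirconium‑catalysed carboalumination (AlMe3, Cp2ZrCl2, ClCH2CH2Cl, rt) adds methyl and aluminium syn to give the alkenylalane F6, which is trapped with ClCO2Et as the single E enoate F7. PPTS in EtOH removes the triethylsilyl group, and the route is rejoined at 20.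

**Further compounds**
F1 | step 4 | mirror image of 7 | CC1=CC(=O)[C@H]2[C@](C)(CO[Si](c3ccccc3)(c3ccccc3)C(C)(C)C)C=CC[C@@]2(C)C1=O
F2 | step 5 | 5‑bromo‑19‑(tert‑butyldiphenylsilyloxy)‑11,12,13,14,15,16‑hexanorlabda‑2,7‑diene‑6,9‑dione (5α‑bromide drawn) | CC1=CC(=O)[C@@]2(Br)[C@@](C)(CO[Si](c3ccccc3)(c3ccccc3)C(C)(C)C)C=CC[C@]2(C)C1=O
F3 | step 13 | 3α‑(triethylsilyloxy)‑6β‑(tert‑butyldimethylsilyloxy)‑19‑(tert‑butyldiphenylsilyloxy)‑14,15‑dinorlabd‑8‑en‑13‑one | CC1=C(CCC(C)=O)[C@@]2(C)CC[C@@H](O[Si](CC)(CC)CC)[C@](C)(CO[Si](c3ccccc3)(c3ccccc3)C(C)(C)C)[C@@H]2[C@H](O[Si](C)(C)C(C)(C)C)C1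
F4 | step 13 | diethyl enol phosphate of F3 (C13=CH2) | CC1=C(CCC(=C)OP(=O)(OCC)OCC)[C@@]2(C)CC[C@@H](O[Si](CC)(CC)CC)[C@](C)(CO[Si](c3ccccc3)(c3ccccc3)C(C)(C)C)[C@@H]2[C@H](O[Si](C)(C)C(C)(C)C)C1
F5 | step 13 | terminal alkyne (C13≡C14H) with 3α‑OTES, 6β‑OTBS, 19‑OTBDPS | CC1=C(CCC#C)[C@@]2(C)CC[C@@H](O[Si](CC)(CC)CC)[C@](C)(CO[Si](c3ccccc3)(c3ccccc3)C(C)(C)C)[C@@H]2[C@H](O[Si](C)(C)C(C)(C)C)C1
F6 | step 13 | (13E)‑alkenyl(dimethyl)alane from F5 | CC1=C(CC/C(C)=C/[Al](C)C)[C@@]2(C)CC[C@@H](O[Si](CC)(CC)CC)[C@](C)(CO[Si](c3ccccc3)(c3ccccc3)C(C)(C)C)[C@@H]2[C@H](O[Si](C)(C)C(C)(C)C)C1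
F7 | step 13 | ethyl (13E)‑3α‑(triethylsilyloxy)‑6β‑(tert‑butyldimethylsilyloxy)‑19‑(tert‑butyldiphenylsilyloxy)labda‑8,13‑dien‑15‑oate | CC1=C(CC/C(C)=C/C(=O)OCC)[C@@]2(C)CC[C@@H](O[Si](CC)(CC)CC)[C@](C)(CO[Si](c3ccccc3)(c3ccccc3)C(C)(C)C)[C@@H]2[C@H](O[Si](C)(C)C(C)(C)C)C1
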